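**Retrosynthetic overview**
1. The target is traced back through late angeloylation of an (S)-benzylic alcohol and reagent-controlled reduction of an aryl methyl ketone to methyl 2-[(2S,3S)-3-acetoxy-5-acetyl-2,3-dihydrobenzofuran-2-yl]acrylate, which already holds the C3 acetate, the acrylate and both ring stereocentres.
2. Key disconnection: both bonds of the dihydrofuran ring (C2–C3 and O1–C2) in a formal (4+1) annulation with acyl relay. The four atoms O1–C7a–C3a–C3 come from 4-acetyl-2-formylphenyl acetate; C2 with its acrylate comes from a chiral 2-(methoxycarbonyl)allyl sulfonium ylide.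
3. Enabling feature: C2 is the allylic CH between O1 and the acrylate α-carbon, i.e. the CH2 of a 2-(methoxycarbonyl)allyl unit that can act first as nucleophile (ylide) and then as electrophile (C–S+). O1 and the C3 oxygen are ortho-related on the benzene ring, so the aryl acetate can pass its acetyl group to the C3 oxygen and free O1 for ring closure.
4. Ring order: the benzene ring is bought; the thiolane ring of the recoverable chiral sulfide is made in step 2 and is not part of the target; the dihydrofuran ring is closed last, in step 5.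

Key step: step 5

Assumption: 5-acetyl-2-hydroxybenzaldehyde and angelic anhydride are taken as catalogue chemicals (the former is otherwise one ortho-formylation away from 4'-hydroxyacetophenone).

**Step 1**
Reactants: 1 (2S,5S)-hexane-2,5-diol
Product: 2 (2S,5S)-hexane-2,5-diyl dimethanesulfonate
Conditions: MsCl (2.4 equiv), Et3N (3 equiv), CH2Cl2, −10 → 0 °C
Reagents that add atoms: methanesulfonyl chloride, CS(=O)(=O)Cl
Why: O-Sulfonylation of both secondary alcohols (mesylation) touches only the O–H bonds, so the two (S)-centres are carried over unchanged.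

**Step 2**
Reactants: 2 (2S,5S)-hexane-2,5-diyl dimethanesulfonate
Product: 3 (2R,5R)-2,5-dimethylthiolane
Conditions: Na2S·9H2O (1.2 equiv), DMSO, rt; pentane extraction, distillation
Reagents that add atoms: sodium sulfide, [Na+].[Na+].[S-2]
Why: Double SN2 thioetherification (intermolecular displacement, then 5-exo-tet closure) inverts each carbinol carbon once, so the (2S,5S)-dimesylate should give the trans (2R,5R)-thiolane.

**Step 3**
Reactants: 3 (2R,5R)-2,5-dimethylthiolane; 4 methyl 2-(bromomethyl)prop-2-enoate
Product: 5 (2R,5R)-1-[2-(methoxycarbonyl)prop-2-en-1-yl]-2,5-dimethylthiolan-1-ium tetrafluoroborate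
Conditions: AgBF4 (1.0 equiv), CH2Cl2, 0 °C → rt, dark; filtration, trituration with Et2O
Reagents that add atoms: silver tetrafluoroborate, [Ag+].F[B-](F)(F)F
Why: S-Alkylation of the thioether by the activated allylic bromide (SN2 and SN2′ attack lead to the same cation) is made irreversible by precipitation of silver bromide, and because the C2 axis of 3 makes its two sulfur lone pairs equivalent a single sulfonium salt forms without a new stereocentre.

**Step 4**
Reactants: 6 5-acetyl-2-hydroxybenzaldehyde
Product: 7 4-acetyl-2-formylphenyl acetate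
Conditions: Ac2O (1.2 equiv), pyridine (2 equiv), CH2Cl2, 0 °C → rt
Reagents that add atoms: acetic anhydride, CC(=O)OC(C)=O
Why: O-Acetylation of the phenol (nucleophilic acyl substitution) masks the phenoxide, keeps the formyl group electrophilic and places the acetyl group that step 5 relays to the C3 oxygen.

**Step 5**
Reactants: 5 (2R,5R)-1-[2-(methoxycarbonyl)prop-2-en-1-yl]-2,5-dimethylthiolan-1-ium tetrafluoroborate; 7 4-acetyl-2-formylphenyl acetate
Product: 11 methyl 2-[(2S,3S)-3-acetoxy-5-acetyl-2,3-dihydro-1-benzofuran-2-yl]prop-2-enoate, via sulfonium ylide 8 (not isolated), via anti-betaine 9 (not isolated), via acyl-shifted phenoxide 10 (not isolated)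
Conditions: 5 (1.0 equiv), LiHMDS (1.0 equiv), THF, −78 °C, 20 min; then 7 (1.1 equiv), −78 → −20 °C; aq NH4Cl
Reagents that add atoms: none
Why: Proposed new method: ylide 8 adds through its sulfur-bearing carbon to the aldehyde of 7 (C2–C3 bond, Corey–Chaykovsky-type addition) to give the lithium anti-betaine 9, whose alkoxide takes the acetyl group from the ortho aryl acetate through a six-membered O→O shift and so releases phenoxide 10, which is already anti-periplanar to the C–S+ bond and displaces the sulfide by a 5-exo-tet SN2 reaction with inversion at C2 (O1–C2 bond), closing the dihydrofuran ring. The closest known chemistry is the formal (4+1) annulation of sulfur ylides with salicylaldehydes, salicyl imines and o-quinone methides to 2,3-dihydrobenzofurans, the chiral-sulfide allyl-ylide epoxidation of aldehydes, and the anionic 1,5-acyl shift that follows nucleophilic addition to O-acyl salicylaldehydes; the merger of ylide addition with the acyl relay is the untested part. C2 is set by the C2-symmetric thiolanium group: the ylide substituent points away from the ring and the aldehyde approaches the ylide face remote from the cis methyl group, the sense by which the (2R,5R)-sulfide is known to give (S,S)-epoxides from benzylic ylides. C3 is set relative to C2 by the kinetically preferred anti addition (aryl group anti to sulfur in the cisoid transition state), and because only one inversion at C2 follows, the anti-betaine maps onto the cis (2S,3S) product, whereas the same betaine would close to a trans epoxide. The step needs the acyl shift to outrun epoxide closure and retro-addition: the acetate is an activated para-acetyl aryl ester held in a six-membered relation to the alkoxide, the shift needs no bond rotation, and lithium in THF at −78 °C holds the betaine in its cisoid form and slows the 3-exo-tet closure, which must pass through the charge-separated anti rotamer. It also needs attack of the ylide at the formyl group and not at the ketone or ester carbonyls, which the higher electrophilicity of an aldehyde that carries no deactivating ortho phenoxide secures.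

**Step 6**
Reactants: 11 methyl 2-[(2S,3S)-3-acetoxy-5-acetyl-2,3-dihydro-1-benzofuran-2-yl]prop-2-enoate
Product: 12 methyl 2-[(2S,3S)-3-acetoxy-5-[(1S)-1-hydroxyethyl]-2,3-dihydro-1-benzofuran-2-yl]prop-2-enoate
Conditions: (R)-2-methyl-CBS-oxazaborolidine (15 mol %), BH3·SMe2 (0.7 equiv), THF, −20 °C, slow addition of 11; MeOH quench
Reagents that add atoms: none
Why: Corey–Bakshi–Shibata reduction, in which the (R)-oxazaborolidine–borane complex binds the ketone with the aryl group as the large substituent and delivers hydride to the Re face, should set the (1S)-carbinol under reagent control while the acrylate, the acetate and the methyl ester are slow to react with borane at −20 °C.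

**Step 7**
Reactants: 12 methyl 2-[(2S,3S)-3-acetoxy-5-[(1S)-1-hydroxyethyl]-2,3-dihydro-1-benzofuran-2-yl]prop-2-enoate
Product: 13 (1S)-1-[(2S,3S)-3-acetoxy-2-(3-methoxy-3-oxoprop-1-en-2-yl)-2,3-dihydro-1-benzofuran-5-yl]ethyl (2Z)-2-methylbut-2-enoate
Conditions: LiHMDS (1.05 equiv), THF, −78 °C; then angelic anhydride (1.3 equiv), −78 → −20 °C; aq NH4Cl
Reagents that add atoms: angelic anhydride, C/C=C(/C)C(=O)OC(=O)/C(C)=C\C
Why: O-Acylation of the lithium alkoxide by the symmetrical anhydride (stereoconservative angeloylation) forms the ester without an acylpyridinium-type adduct at the enoyl unit, so the (Z)-geometry of the 2-methylbut-2-enoyl group and the carbinol configuration (C–O bond untouched) should both be retained.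

**Compound list**
1 | (2S,5S)-hexane-2,5-diol | C[C@H](O)CC[C@H](C)O | starting material
2 | (2S,5S)-hexane-2,5-diyl dimethanesulfonate | C[C@H](OS(C)(=O)=O)CC[C@H](C)OS(C)(=O)=O | intermediate
3 | (2R,5R)-2,5-dimethylthiolane | C[C@@H]1CC[C@@H](C)S1 | intermediate
4 | methyl 2-(bromomethyl)prop-2-enoate | C=C(CBr)C(=O)OC | starting material
5 | (2R,5R)-1-[2-(methoxycarbonyl)prop-2-en-1-yl]-2,5-dimethylthiolan-1-ium tetrafluoroborate | C[C@@H]1CC[C@@H](C)[S+]1CC(=C)C(=O)OC.F[B-](F)(F)F | intermediate
6 | 5-acetyl-2-hydroxybenzaldehyde | CC(=O)c1ccc(O)c(C=O)c1 | starting material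
7 | 4-acetyl-2-formylphenyl acetate | CC(=O)Oc1ccc(C(C)=O)cc1C=O | intermediate
8 | sulfonium ylide: methyl 2-{[(2R,5R)-2,5-dimethylthiolan-1-ium-1-yl]methanidyl}prop-2-enoate | C[C@@H]1CC[C@@H](C)[S+]1[CH-]C(=C)C(=O)OC | intermediate (not isolated)
9 | anti-betaine: (1S,2R)-1-(2-acetoxy-5-acetylphenyl)-2-[(2R,5R)-2,5-dimethylthiolan-1-ium-1-yl]-3-(methoxycarbonyl)but-3-en-1-olate (Li+ and BF4− as spectator ions) | C[C@@H]1CC[C@@H](C)[S+]1[C@H](C(=C)C(=O)OC)[C@@H]([O-])c1cc(C(C)=O)ccc1OC(C)=O | intermediate (not isolated)
10 | acyl-shifted phenoxide: 2-{(1S,2R)-1-acetoxy-2-[(2R,5R)-2,5-dimethylthiolan-1-ium-1-yl]-3-(methoxycarbonyl)but-3-en-1-yl}-4-acetylphenolate | C[C@@H]1CC[C@@H](C)[S+]1[C@H](C(=C)C(=O)OC)[C@@H](OC(C)=O)c1cc(C(C)=O)ccc1[O-] | intermediate (not isolated)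
11 | methyl 2-[(2S,3S)-3-acetoxy-5-acetyl-2,3-dihydro-1-benzofuran-2-yl]prop-2-enoate | C=C(C(=O)OC)[C@@H]1Oc2ccc(C(C)=O)cc2[C@@H]1OC(C)=O | intermediate
12 | methyl 2-[(2S,3S)-3-acetoxy-5-[(1S)-1-hydroxyethyl]-2,3-dihydro-1-benzofuran-2-yl]prop-2-enoate | C=C(C(=O)OC)[C@@H]1Oc2ccc([C@H](C)O)cc2[C@@H]1OC(C)=O | intermediate
13 | (1S)-1-[(2S,3S)-3-acetoxy-2-(3-methoxy-3-oxoprop-1-en-2-yl)-2,3-dihydro-1-benzofuran-5-yl]ethyl (2Z)-2-methylbut-2-enoate | C=C(C(=O)OC)[C@@H]1Oc2ccc([C@H](C)OC(=O)/C(C)=C\C)cc2[C@@H]1OC(C)=O | target

**Step count and risks**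
Total steps: 7. Longest linear sequence: 6 (steps 1, 2, 3, 5, 6, 7).

Step 5 (bears the label). What may go wrong: closure of the betaine to the trans vinyl epoxide before the acetyl group has moved; leakage through the syn-betaine to the trans dihydrobenzofuran; SN2′ closure of the phenoxide to a seven-membered ring; incomplete facial control by the sulfide. The fallback uses known reactions, sets out from 6 and returns at 11. Silylation of the phenol (TIPSCl, imidazole, DMF) gives 5-acetyl-2-[(triisopropylsilyl)oxy]benzaldehyde F1. Chiral-sulfonium epoxidation with salt 5 (phosphazene base P2-Et, CH2Cl2, −78 °C), where reversible syn-betaine formation restores trans selectivity, gives methyl 2-[(2S,3S)-3-{5-acetyl-2-[(triisopropylsilyl)oxy]phenyl}oxiran-2-yl]prop-2-enoate F2. Buffered desilylation (TBAF, AcOH, THF, 0 °C) gives the phenol methyl 2-[(2S,3S)-3-(5-acetyl-2-hydroxyphenyl)oxiran-2-yl]prop-2-enoate F3. Palladium(0)-catalysed allylic etherification (Pd2(dba)3, PPh3 or a matched C2-symmetric diphosphine, CH2Cl2, rt) ionises the vinyl epoxide with inversion, and the phenol attacks the internal π-allyl carbon anti to palladium (5-exo). Net retention at C2 turns the trans epoxide into the cis alcohol methyl 2-[(2S,3S)-5-acetyl-3-hydroxy-2,3-dihydro-1-benzofuran-2-yl]prop-2-enoate F4. Acetylation (Ac2O, pyridine) then gives 11.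

Step 7. What may go wrong: Z → E isomerisation of the angeloyl unit to the tigloyl unit during acyl transfer; base-induced loss of the C3 acetate; ionisation of the p-alkoxybenzylic C–O bond. The fallback builds the (Z)-enoate on the substrate instead of transferring it, sets out from 12 and returns at 13. Steglich esterification of 12 with 2-[bis(2,2,2-trifluoroethoxy)phosphoryl]propanoic acid (EDC·HCl, DMAP, CH2Cl2, 0 °C) gives the phosphonate ester (1S)-1-[(2S,3S)-3-acetoxy-2-(3-methoxy-3-oxoprop-1-en-2-yl)-2,3-dihydro-1-benzofuran-5-yl]ethyl 2-[bis(2,2,2-trifluoroethoxy)phosphoryl]propanoate F5 (both epimers at the phosphonate carbon). Still–Gennari olefination with acetaldehyde (KHMDS, 18-crown-6, THF, −78 °C) should then give the (Z)-2-methylbut-2-enoate 13.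

Step 6. What may go wrong: borane attack on the acrylate or the esters competing with ketone reduction; incomplete reagent control at the remote ketone. The fallback replaces asymmetric reduction by resolution, sets out from 11 and returns at 12. Luche reduction (NaBH4, CeCl3·7H2O, MeOH, −40 °C) gives 12 together with its epimer methyl 2-[(2S,3S)-3-acetoxy-5-[(1R)-1-hydroxyethyl]-2,3-dihydro-1-benzofuran-2-yl]prop-2-enoate F6. Lipase-catalysed acetylation (Candida antarctica lipase B, vinyl acetate, MTBE, 30 °C), which should acylate the (1R)-carbinol preferentially, converts that epimer into methyl 2-[(2S,3S)-3-acetoxy-5-[(1R)-1-acetoxyethyl]-2,3-dihydro-1-benzofuran-2-yl]prop-2-enoate F7. Unreacted 12 is separated by chromatography.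

**Further compounds**
F1 | step 5 | 5-acetyl-2-[(triisopropylsilyl)oxy]benzaldehyde | CC(=O)c1ccc(O[Si](C(C)C)(C(C)C)C(C)C)c(C=O)c1
F2 | step 5 | methyl 2-[(2S,3S)-3-{5-acetyl-2-[(triisopropylsilyl)oxy]phenyl}oxiran-2-yl]prop-2-enoate | C=C(C(=O)OC)[C@@H]1O[C@H]1c1cc(C(C)=O)ccc1O[Si](C(C)C)(C(C)C)C(C)C
F3 | step 5 | methyl 2-[(2S,3S)-3-(5-acetyl-2-hydroxyphenyl)oxiran-2-yl]prop-2-enoate | C=C(C(=O)OC)[C@@H]1O[C@H]1c1cc(C(C)=O)ccc1O
F4 | step 5 | methyl 2-[(2S,3S)-5-acetyl-3-hydroxy-2,3-dihydro-1-benzofuran-2-yl]prop-2-enoate | C=C(C(=O)OC)[C@@H]1Oc2ccc(C(C)=O)cc2[C@@H]1O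
F5 | step 7 | (1S)-1-[(2S,3S)-3-acetoxy-2-(3-methoxy-3-oxoprop-1-en-2-yl)-2,3-dihydro-1-benzofuran-5-yl]ethyl 2-[bis(2,2,2-trifluoroethoxy)phosphoryl]propanoate | C=C(C(=O)OC)[C@@H]1Oc2ccc([C@H](C)OC(=O)C(C)P(=O)(OCC(F)(F)F)OCC(F)(F)F)cc2[C@@H]1OC(C)=O
F6 | step 6 | methyl 2-[(2S,3S)-3-acetoxy-5-[(1R)-1-hydroxyethyl]-2,3-dihydro-1-benzofuran-2-yl]prop-2-enoate | C=C(C(=O)OC)[C@@H]1Oc2ccc([C@@H](C)O)cc2[C@@H]1OC(C)=O
F7 | step 6 | methyl 2-[(2S,3S)-3-acetoxy-5-[(1R)-1-acetoxyethyl]-2,3-dihydro-1-benzofuran-2-yl]prop-2-enoate | C=C(C(=O)OC)[C@@H]1Oc2ccc([C@@H](C)OC(C)=O)cc2[C@@H]1OC(C)=O
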